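**Retrosynthetic overview**
1. Target ⇐ bicyclic keto lactone 14. The lactone C=O on C4 is a temporary second acceptor and tether; hydroxide opens it, CO2 is lost, and the C3–CH2OH, the C4–H and both phenols appear in one operation.
2. 14 ⇐ cyclopropane 12 + formaldehyde. A Lewis-acid (3+2) annulation makes O1–C2 and C4–C5, i.e. the whole oxolane ring, with inversion at C2.
3. Enabling feature: across C3 of the oxolane, C2 is benzylic to an electron-rich 4-oxy-3,5-dimethoxyphenyl ring (cation-stabilising) and C4 is alpha to the aryl ketone C=O (enolate-stabilising). C2–C3–C4 is therefore a latent 1,3-zwitterion (a donor–acceptor cyclopropane), the O1–C5H2 unit between its ends is formaldehyde, and the CH2OH on C3 lets a γ-lactone tie C3 to C4.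
4. 12 ⇐ lactone 9 (aldol with silylated syringaldehyde 2, then oxidation) ⇐ (Z)-cinnamyl diazoacetate 8 by catalytic enantioselective intramolecular cyclopropanation, the only step that buys absolute configuration ⇐ syringaldehyde 1, the source of both aryl rings.
5. Ring order: cyclopropane and γ-lactone together (step 6); oxolane at the cost of the cyclopropane (step 9); γ-lactone removed (step 10).

Key step: step 9

Remarks:
- Locants: O1, C2 (aryl-bearing), C3 (CH2OH-bearing, CH2OH carbon = C9), C4 (aroyl-bearing) and C5 (CH2) are the oxolane atoms of the target.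
- Abbreviations: TBS = tert-butyldimethylsilyl; ArTBS = 4-(TBSO)-3,5-dimethoxyphenyl; Rh2(5R-MEPY)4 = dirhodium tetrakis[methyl (5R)-2-oxopyrrolidine-5-carboxylate] (divalent rhodium).
- Assumption: diazo ester 8 follows the facial sense known for simple allylic diazoacetates with this catalyst family (the 5S catalyst gives the (1R,5S) parent lactone), so the 5R catalyst is chosen.
- Formaldehyde is used as a monomer solution cracked from commercial paraformaldehyde. Ionisable intermediates are listed in their neutral form.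

**Route**

Step 1
Reactants: 1 syringaldehyde (4-hydroxy-3,5-dimethoxybenzaldehyde)
Product: 2 4-(tert-butyldimethylsilyloxy)-3,5-dimethoxybenzaldehyde
Conditions: TBSCl, imidazole, DMF, 23 °C
Reagents that add atoms: tert-butyldimethylsilyl chloride (TBSCl), CC(C)(C)[Si](C)(C)Cl
Why: Imidazole-promoted silyl ether formation masks the acidic phenol for the base- and carbenoid-mediated steps, keeps the ring a moderate donor, and the group is cleaved by hydroxide in step 10.

Step 2
Reactants: 2 4-(TBSO)-3,5-dimethoxybenzaldehyde; 3 methyl bis(2,2,2-trifluoroethyl)phosphonoacetate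
Product: 4 methyl (2Z)-3-[4-(TBSO)-3,5-dimethoxyphenyl]prop-2-enoate
Conditions: KN(SiMe3)2, 18-crown-6, THF, −78 °C
Reagents that add atoms: none
Why: Still–Gennari variant of the Horner–Wadsworth–Emmons olefination, in which the bis(trifluoroethyl) phosphonate anion under dissociating conditions eliminates from the kinetic adduct and should give the Z-enoate; this geometry later becomes the endo (cis) placement of the aryl group on the cyclopropane.

Step 3
Reactants: 4 methyl (2Z)-3-[4-(TBSO)-3,5-dimethoxyphenyl]prop-2-enoate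
Product: 5 (2Z)-3-[4-(TBSO)-3,5-dimethoxyphenyl]prop-2-en-1-ol
Conditions: i-Bu2AlH (2.2 equiv), CH2Cl2, −78 °C; aq. KNaC4H4O6
Reagents that add atoms: none
Why: 1,2-Reduction of the enoate by the aluminium hydride at low temperature should give the allylic alcohol without touching the aryl silyl ether or isomerising the Z-alkene.

Step 4
Reactants: 5 (2Z)-3-[4-(TBSO)-3,5-dimethoxyphenyl]prop-2-en-1-ol; 6 bromoacetyl bromide
Product: 7 (2Z)-3-[4-(TBSO)-3,5-dimethoxyphenyl]prop-2-en-1-yl bromoacetate
Conditions: NaHCO3, MeCN, 0 °C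
Reagents that add atoms: none
Why: O-Acylation of the primary allylic alcohol by an acid bromide, buffered so that HBr cannot ionise or isomerise the electron-rich Z-cinnamyl system.

Step 5
Reactants: 7 (2Z)-3-[4-(TBSO)-3,5-dimethoxyphenyl]prop-2-en-1-yl bromoacetate
Product: 8 (2Z)-3-[4-(TBSO)-3,5-dimethoxyphenyl]prop-2-en-1-yl diazoacetate
Conditions: TsNHNHTs, DBU, THF, 0 °C
Reagents that add atoms: N,N'-bis(p-toluenesulfonyl)hydrazine, Cc1ccc(cc1)S(=O)(=O)NNS(=O)(=O)c1ccc(C)cc1
Why: Diazoacetate synthesis from a bromoacetate: N-alkylation of the ditosylhydrazine followed by base-induced loss of two sulfinate ions releases the diazo group under mild conditions.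

Step 6
Reactants: 8 (2Z)-3-[4-(TBSO)-3,5-dimethoxyphenyl]prop-2-en-1-yl diazoacetate
Product: 9 (1S,5R,6S)-6-[4-(TBSO)-3,5-dimethoxyphenyl]-3-oxabicyclo[3.1.0]hexan-2-one (aryl endo)
Conditions: Rh2(5R-MEPY)4 (1 mol %), CH2Cl2, 40 °C, slow addition of 8
Reagents that add atoms: none
Why: Enantioselective intramolecular cyclopropanation of an allylic diazoacetate through a chiral dirhodium carboxamidate carbenoid: the stereospecific addition turns the Z-alkene into the all-cis cyclopropane (aryl endo), and the catalyst selects the alkene face and thereby fixes all three stereocentres, Z-allylic diazoacetates being the best-behaved substrates of this catalyst class.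

Step 7
Reactants: 9 (1S,5R,6S)-6-ArTBS-3-oxabicyclo[3.1.0]hexan-2-one; 2 4-(TBSO)-3,5-dimethoxybenzaldehyde
Product: 11 (1S,5R,6R)-6-ArTBS-1-[hydroxy(ArTBS)methyl]-3-oxabicyclo[3.1.0]hexan-2-one (both carbinol epimers), via lithium enolate 10 (not isolated)
Conditions: LiN(i-Pr)2 (1.1 equiv), THF, −78 °C; then 2, −78 °C; aq. NH4Cl
Reagents that add atoms: none
Why: Aldol addition of the lithium enolate of the cyclopropane-fused lactone to the non-enolisable aldehyde; the bridgehead carbon can bond to the electrophile only through its exo valence, so its configuration is retained, and the carbinol configuration is of no consequence because it is oxidised in step 8.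

Step 8
Reactants: 11 (1S,5R,6R)-6-ArTBS-1-[hydroxy(ArTBS)methyl]-3-oxabicyclo[3.1.0]hexan-2-one
Product: 12 (1S,5R,6R)-1-[4-(TBSO)-3,5-dimethoxybenzoyl]-6-[4-(TBSO)-3,5-dimethoxyphenyl]-3-oxabicyclo[3.1.0]hexan-2-one
Conditions: Dess–Martin periodinane, CH2Cl2, 23 °C
Reagents that add atoms: none
Why: Dess–Martin oxidation of the secondary benzylic alcohol under neutral conditions avoids retro-aldol cleavage and installs the aryl ketone, completing the ketone/lactone acceptor pair of the donor–acceptor cyclopropane.

Step 9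
Reactants: 12 (1S,5R,6R)-1-[4-(TBSO)-3,5-dimethoxybenzoyl]-6-ArTBS-3-oxabicyclo[3.1.0]hexan-2-one; 13 formaldehyde (monomer, from cracked paraformaldehyde)
Product: 14 (1R,5R,6S)-1-[4-(TBSO)-3,5-dimethoxybenzoyl]-6-[4-(TBSO)-3,5-dimethoxyphenyl]-3,7-dioxabicyclo[3.3.0]octan-2-one (cis-fused; aryl exo)
Conditions: CH2O (5 equiv, CH2Cl2 solution, slow addition), Sc(OTf)3 (10 mol %), 4 Å MS, CH2Cl2, −40 → 0 °C
Reagents that add atoms: none
Why: Lewis-acid-catalysed formal (3+2) annulation of a donor–acceptor cyclopropane with an aldehyde: Sc(OTf)3 chelates the ketone and lactone carbonyls of 12 and polarises the bond between the acceptor carbon and the benzylic donor carbon, the formaldehyde oxygen attacks that benzylic carbon from the side opposite the breaking bond (SN2-like, new O1–C2 bond), and the scandium keto-lactone enolate then adds through carbon to the resulting O-alkylated formaldehyde oxocarbenium ion (new C4–C5 bond). The closest known reaction type is the Lewis-acid-catalysed aldehyde annulation of 2-arylcyclopropane-1,1-dicarbonyl compounds to tetrahydrofurans, used here with the simplest aldehyde and a keto-lactone acceptor pair. The one ring closed is the oxolane, by a 5-(enolexo)-endo-trig aldol-type attack of the enolate carbon on the oxocarbenium carbon, the closure that operates in these cationic 2-oxonia intermediates. C2 is set by inversion, which turns the endo aryl group of 12 into the exo aryl group of 14 (trans to the CH2O arm on C3); C3 is carried through untouched; and the quaternary C4 can only form cis-fused because the lactone tether holds its carbonyl on the face of the CH2O arm, which leaves the aroyl group trans to that arm. The step needs cleavage of only the bond to the aryl-stabilised carbon, stereospecific rather than ionised opening (the twisted 4-silyloxy group between two methoxy groups makes the ring a moderate donor, the temperature is low, and the exo-aryl product is also the more stable epimer), and capture by formaldehyde rather than O-cyclisation of the ketone to a dihydrofuran (the chelated enolate holds the ketone oxygen syn to the lactone carbonyl and away from the benzylic carbon, and that dihydrofuran would carry a trigonal carbon at a 5/5 ring fusion).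

Step 10
Reactants: 14 (1R,5R,6S)-1-[4-(TBSO)-3,5-dimethoxybenzoyl]-6-ArTBS-3,7-dioxabicyclo[3.3.0]octan-2-one
Product: 17 (4-hydroxy-3,5-dimethoxyphenyl)[(3S,4R,5S)-5-(4-hydroxy-3,5-dimethoxyphenyl)-4-(hydroxymethyl)oxolan-3-yl]methanone (CID53356211), via hydroxy keto acid 15 (not isolated), via C4-epimeric ketone 16 (not isolated)
Conditions: LiOH·H2O (6 equiv), THF/H2O, 0 → 23 °C; 1 M HCl to pH 3, 45 °C; extract; then DBU (1 equiv), THF, 23 °C
Reagents that add atoms: none
Why: Saponification of the ketone-activated γ-lactone with concurrent hydroxide cleavage of both aryl silyl ethers, decarboxylation of β-keto acid 15 through its cyclic six-membered transition state on mild acidification (ketonisation of the enol is expected to give at least partly the cis epimer 16), and DBU-mediated α-epimerisation of the ketone, which sets C4 under thermodynamic control with the aroyl group trans to the adjacent CH2OH while C2 and C3 are untouched.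

**Compound list**
1 | syringaldehyde (4-hydroxy-3,5-dimethoxybenzaldehyde) | COc1cc(C=O)cc(OC)c1O | starting material
2 | 4-(tert-butyldimethylsilyloxy)-3,5-dimethoxybenzaldehyde | COc1cc(C=O)cc(OC)c1O[Si](C)(C)C(C)(C)C | intermediate
3 | methyl bis(2,2,2-trifluoroethyl)phosphonoacetate | COC(=O)CP(=O)(OCC(F)(F)F)OCC(F)(F)F | starting material
4 | methyl (2Z)-3-[4-(TBSO)-3,5-dimethoxyphenyl]prop-2-enoate | COC(=O)/C=C\c1cc(OC)c(O[Si](C)(C)C(C)(C)C)c(OC)c1 | intermediate
5 | (2Z)-3-[4-(TBSO)-3,5-dimethoxyphenyl]prop-2-en-1-ol | OC/C=C\c1cc(OC)c(O[Si](C)(C)C(C)(C)C)c(OC)c1 | intermediate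
6 | bromoacetyl bromide | BrCC(Br)=O | starting material
7 | (2Z)-3-[4-(TBSO)-3,5-dimethoxyphenyl]prop-2-en-1-yl bromoacetate | BrCC(=O)OC/C=C\c1cc(OC)c(O[Si](C)(C)C(C)(C)C)c(OC)c1 | intermediate
8 | (2Z)-3-[4-(TBSO)-3,5-dimethoxyphenyl]prop-2-en-1-yl diazoacetate | [N-]=[N+]=CC(=O)OC/C=C\c1cc(OC)c(O[Si](C)(C)C(C)(C)C)c(OC)c1 | intermediate
9 | (1S,5R,6S)-6-[4-(TBSO)-3,5-dimethoxyphenyl]-3-oxabicyclo[3.1.0]hexan-2-one (all-cis cyclopropane, aryl endo) | O=C1[C@H]2[C@@H](c3cc(OC)c(O[Si](C)(C)C(C)(C)C)c(OC)c3)[C@H]2CO1 | intermediate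
10 | lithium enolate of 9 (C1=C2 enolate; C5 and C6 as in 9) | [Li+].[O-]C1=C2[C@@H](c3cc(OC)c(O[Si](C)(C)C(C)(C)C)c(OC)c3)[C@H]2CO1 | intermediate (not isolated)
11 | (1S,5R,6R)-6-ArTBS-1-[hydroxy(ArTBS)methyl]-3-oxabicyclo[3.1.0]hexan-2-one (carbinol carbon: both epimers) | O=C1[C@@]2(C(O)c3cc(OC)c(O[Si](C)(C)C(C)(C)C)c(OC)c3)[C@@H](c3cc(OC)c(O[Si](C)(C)C(C)(C)C)c(OC)c3)[C@H]2CO1 | intermediate
12 | (1S,5R,6R)-1-[4-(TBSO)-3,5-dimethoxybenzoyl]-6-[4-(TBSO)-3,5-dimethoxyphenyl]-3-oxabicyclo[3.1.0]hexan-2-one (aryl endo) | O=C1[C@@]2(C(=O)c3cc(OC)c(O[Si](C)(C)C(C)(C)C)c(OC)c3)[C@@H](c3cc(OC)c(O[Si](C)(C)C(C)(C)C)c(OC)c3)[C@H]2CO1 | intermediate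
13 | formaldehyde (monomer, cracked from paraformaldehyde) | C=O | starting material
14 | (1R,5R,6S)-1-[4-(TBSO)-3,5-dimethoxybenzoyl]-6-[4-(TBSO)-3,5-dimethoxyphenyl]-3,7-dioxabicyclo[3.3.0]octan-2-one (cis-fused, aryl exo) | O=C(c3cc(OC)c(O[Si](C)(C)C(C)(C)C)c(OC)c3)[C@]12CO[C@H](c3cc(OC)c(O[Si](C)(C)C(C)(C)C)c(OC)c3)[C@H]1COC2=O | intermediate
15 | (3R,4R,5S)-3-(4-hydroxy-3,5-dimethoxybenzoyl)-5-(4-hydroxy-3,5-dimethoxyphenyl)-4-(hydroxymethyl)oxolane-3-carboxylic acid | O=C(c3cc(OC)c(O)c(OC)c3)[C@]2(C(=O)O)CO[C@H](c3cc(OC)c(O)c(OC)c3)[C@H]2CO | intermediate (not isolated)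
16 | (4-hydroxy-3,5-dimethoxyphenyl)[(3R,4R,5S)-5-(4-hydroxy-3,5-dimethoxyphenyl)-4-(hydroxymethyl)oxolan-3-yl]methanone (C4 epimer, aroyl cis to CH2OH) | COc1cc(C(=O)[C@H]2CO[C@H](c3cc(OC)c(O)c(OC)c3)[C@H]2CO)cc(OC)c1O | intermediate (not isolated)
17 | (4-hydroxy-3,5-dimethoxyphenyl)[(3S,4R,5S)-5-(4-hydroxy-3,5-dimethoxyphenyl)-4-(hydroxymethyl)oxolan-3-yl]methanone (all-trans) | COc1cc(C(=O)[C@@H]2CO[C@H](c3cc(OC)c(O)c(OC)c3)[C@H]2CO)cc(OC)c1O | target

**Totals and risks**
Total step count: 10. Longest linear sequence: 10 steps, from syringaldehyde 1 (aldehyde 2 is used twice).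

Steps most likely to fail:

1. Step 9. What may go wrong: ionisation of the benzylic bond instead of SN2-like opening (loss of stereospecificity), O-cyclisation of the ketone (Cloke–Wilson-type rearrangement), insertion of more than one formaldehyde unit or polymerisation of formaldehyde on the Lewis acid, and hydroxymethylation of the electron-rich arenes. Fallback, setting out from 12 and returning to the route at 17: replace Lewis-acid activation by an anionic relay. Treatment of 12 with Bu4NF (2.5 equiv) and paraformaldehyde in THF at 0 °C should remove both aryl silyl groups. The 4-phenoxide of the donor ring then opens the cyclopropane by 1,6-elimination to a p-quinone methide that carries the stabilised keto-lactone enolate; this is the base-mediated counterpart of the opening of 2-(4-hydroxyaryl)cyclopropane-1,1-dicarbonyl compounds. The enolate hydroxymethylates reversibly, and only the adduct whose CH2O arm is cis to the quinone methide side chain can close by 5-exo-trig oxa-1,6-addition. That closure restores the arene and should give the bis-phenol keto lactone F1 with the aryl group in the less hindered exo position. F1 is then taken through the conditions of step 10 (no silyl ethers left to cleave) to 17.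

2. Step 7. What may go wrong: incomplete or unstable enolate formation at the strained cyclopropane carbon, self-condensation of the lactone, and retro-aldol cleavage on work-up. Fallback, setting out from 8 and returning at 12: introduce the aroyl group before the cyclopropane exists. Diazoacetate 8 is deprotonated with LiN(i-Pr)2 (THF, −78 °C) and added to aldehyde 2 to give the β-hydroxy-α-diazo ester F2. Oxidation (Dess–Martin periodinane or MnO2) gives the α-diazo-β-keto ester F3. Intramolecular cyclopropanation of this acceptor/acceptor carbenoid with CuOTf (monovalent copper) and a C2-symmetric bis(oxazoline) ligand in CH2Cl2 should give 12 directly, the Z geometry again delivering the endo aryl group. If the enantioselectivity of this less selective carbenoid class is insufficient, 12 is enriched by crystallisation or chiral chromatography.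

3. Step 10. What may go wrong: re-lactonisation of the γ-hydroxy acid outrunning decarboxylation on acidification, retro-Claisen attack of hydroxide at the ketone, lactol trapping of the cis epimer, and base-induced β-alkoxy elimination (opening of the oxolane) during the DBU stage. Fallback, setting out from 14 and returning at 17: cap the primary alcohol before any free acid exists. After the same saponification (LiOH, THF/H2O) the crude salt of 15 is dried and persilylated (TBSCl, imidazole, DMF) to the tetrasilyl compound F4 (three silyl ethers and a silyl ester). Mild aqueous work-up cleaves only the silyl ester to give the tris-silyl keto acid F5, which decarboxylates on warming (toluene, 60 °C) to the tris-silyl ketone F6. F6 can neither re-lactonise nor form a lactol; it is equilibrated at C4 with DBU and then desilylated with Bu4NF/AcOH to 17.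

**Further compounds**
F1 | step 9 | (1R,5R,6S)-1-(4-hydroxy-3,5-dimethoxybenzoyl)-6-(4-hydroxy-3,5-dimethoxyphenyl)-3,7-dioxabicyclo[3.3.0]octan-2-one | O=C(c3cc(OC)c(O)c(OC)c3)[C@]12CO[C@H](c3cc(OC)c(O)c(OC)c3)[C@H]1COC2=O
F2 | step 7 | (2Z)-3-ArTBS-prop-2-en-1-yl 2-diazo-3-hydroxy-3-ArTBS-propanoate (carbinol: both epimers) | [N-]=[N+]=C(C(O)c1cc(OC)c(O[Si](C)(C)C(C)(C)C)c(OC)c1)C(=O)OC/C=C\c1cc(OC)c(O[Si](C)(C)C(C)(C)C)c(OC)c1
F3 | step 7 | (2Z)-3-ArTBS-prop-2-en-1-yl 2-diazo-3-oxo-3-ArTBS-propanoate | [N-]=[N+]=C(C(=O)c1cc(OC)c(O[Si](C)(C)C(C)(C)C)c(OC)c1)C(=O)OC/C=C\c1cc(OC)c(O[Si](C)(C)C(C)(C)C)c(OC)c1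
F4 | step 10 | tert-butyldimethylsilyl (3R,4R,5S)-3-[4-(TBSO)-3,5-dimethoxybenzoyl]-5-[4-(TBSO)-3,5-dimethoxyphenyl]-4-[(TBSO)methyl]oxolane-3-carboxylate | O=C(c3cc(OC)c(O[Si](C)(C)C(C)(C)C)c(OC)c3)[C@]2(C(=O)O[Si](C)(C)C(C)(C)C)CO[C@H](c3cc(OC)c(O[Si](C)(C)C(C)(C)C)c(OC)c3)[C@H]2CO[Si](C)(C)C(C)(C)C
F5 | step 10 | (3R,4R,5S)-3-[4-(TBSO)-3,5-dimethoxybenzoyl]-5-[4-(TBSO)-3,5-dimethoxyphenyl]-4-[(TBSO)methyl]oxolane-3-carboxylic acid | O=C(c3cc(OC)c(O[Si](C)(C)C(C)(C)C)c(OC)c3)[C@]2(C(=O)O)CO[C@H](c3cc(OC)c(O[Si](C)(C)C(C)(C)C)c(OC)c3)[C@H]2CO[Si](C)(C)C(C)(C)C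
F6 | step 10 | [4-(TBSO)-3,5-dimethoxyphenyl]{(3S,4R,5S)-5-[4-(TBSO)-3,5-dimethoxyphenyl]-4-[(TBSO)methyl]oxolan-3-yl}methanone | COc1cc(C(=O)[C@@H]2CO[C@H](c3cc(OC)c(O[Si](C)(C)C(C)(C)C)c(OC)c3)[C@H]2CO[Si](C)(C)C(C)(C)C)cc(OC)c1O[Si](C)(C)C(C)(C)C
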